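**Plan**
- Retrosynthesis: the epoxide goes last (directed epoxidation of the chain allylic alcohol). In C1=C(CH3)CHO the formyl group is cis to methine C6, which carries the arm, so formyl carbon and arm are tied into a six-membered enone, ring A, fused at C1–C6.
- Ring A is cut at C1=C(CH3) (aldol condensation of a 1,5-diketone) and at C6–CH2 (Michael addition). C5–CH3 and C5–chain are cut as two conjugate additions to a 4-hydroxy-4-methylcyclohexenone. The chain is cut at its two CH2–CH= bonds.
- Forward: the chain comes from prenal by propargylation and two rounds of carboalumination/iodination, joined by Negishi coupling and oxirane opening. Ring B comes from geraniol via (S)-linalool and ring-closing metathesis; chain, methyl and arm are then added in that order.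
- Ring A is closed, hydroxylated beside its carbonyl and cleaved there to a Z-enoate and an aldehyde. The aldehyde gains one carbon (Wittig, hydroboration), the ester is taken to the enal, and desilylation and epoxidation finish.
- Stereochemistry: C4 from Sharpless epoxidation; C5 from alkoxide-directed methyl delivery cis to the C4 oxygen; C6 from axial Michael addition anti to the chain; the chain carbinol from a chiral phosphoric acid propargylation; the epoxide from allylic-strain-controlled directed epoxidation; E-alkenes from syn-carbometalation; the Z-enal from ring A.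

Key step: step 21

Conventions: ring B is numbered as in the target core (C1 carbonyl, later the ring alkene carbon; C4 carbinol; C5 quaternary; C6 methine). "SC" in names is the (3E,7E,10S)-10-(tert-butyldimethylsilyloxy)-4,8,12-trimethyltrideca-3,7,11-trien-1-yl side chain.
Remark: the (S)-acid is used in step 1 on the assumption that binaphthyl phosphoric acids of the (R)-series direct the boronate to the Re face of the aldehyde.
Remark: the C4 oxygen is carried as the trimethylsilyl ether installed in step 19; on this hindered tertiary carbinol it is expected to persist until step 28.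

**Chain**

Step 1
Reactants: 1 3-methylbut-2-enal (prenal); 2 allenylboronic acid pinacol ester
Product: 4 (4S)-6-methylhept-5-en-1-yn-4-ol, via pinacol borate ester 3 (not isolated)
Conditions: (S)-TRIP phosphoric acid (5 mol%), 4 Å MS, toluene, −20 °C; aqueous work-up
Reagents that add atoms: none
Why: Chiral phosphoric acid catalysed propargylation of an aldehyde with an allenylboronate through a closed six-membered transition state, in which the acid binds the boronate and shields one aldehyde face so that the (S)-carbinol should form.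

Step 2
Reactants: 4 (4S)-6-methylhept-5-en-1-yn-4-ol
Product: 5 (4S)-4-(tert-butyldimethylsilyloxy)-6-methylhept-5-en-1-yne
Conditions: t-BuMe2SiCl, imidazole, DMF, rt
Reagents that add atoms: tert-butyldimethylsilyl chloride CC(C)(C)[Si](C)(C)Cl
Why: Standard silylation of a secondary alcohol, which leaves the stereocentre untouched.

Step 3
Reactants: 5 (4S)-4-(tert-butyldimethylsilyloxy)-6-methylhept-5-en-1-yne
Product: 7 (1E,4S)-4-(tert-butyldimethylsilyloxy)-1-iodo-2,6-dimethylhepta-1,5-diene, via alkenylalane 6 (not isolated)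
Conditions: AlMe3 (2.5 equiv), Cp2ZrCl2 (0.2 equiv), H2O (1 equiv), CH2Cl2, −20 °C; then I2, THF, −20 → 0 °C
Reagents that add atoms: trimethylaluminium C[Al](C)C; iodine II
Why: Water-accelerated Negishi carboalumination adds methyl and aluminium syn across the terminal alkyne and iodinolysis proceeds with retention, which fixes the E geometry, while the low temperature should spare the allylic silyl ether.

Step 4
Reactants: 7 (1E,4S)-4-(tert-butyldimethylsilyloxy)-1-iodo-2,6-dimethylhepta-1,5-diene; 8 (4-iodobut-1-yn-1-yl)trimethylsilane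
Product: 11 (4S,6E)-4-(tert-butyldimethylsilyloxy)-2,6-dimethylundeca-2,6-dien-10-yne, via organozinc iodide 9 (not isolated), via silylated enyne 10 (not isolated)
Conditions: 8, Zn dust, LiCl, THF, 40 °C; then 7, Pd(PPh3)4 (5 mol%), THF, rt; then K2CO3, MeOH, rt
Reagents that add atoms: none
Why: Zinc insertion into the primary iodide and Negishi sp2–sp3 coupling with retention of alkene geometry, followed by carbonate methanolysis, which removes only the alkynyl silyl group.

Step 5
Reactants: 11 (4S,6E)-4-(tert-butyldimethylsilyloxy)-2,6-dimethylundeca-2,6-dien-10-yne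
Product: 13 (1E,5E,8S)-8-(tert-butyldimethylsilyloxy)-1-iodo-2,6,10-trimethylundeca-1,5,9-triene, via alkenylalane 12 (not isolated)
Conditions: AlMe3 (2.5 equiv), Cp2ZrCl2 (0.2 equiv), H2O (1 equiv), CH2Cl2, −20 °C; then I2, THF, −20 → 0 °C
Reagents that add atoms: trimethylaluminium C[Al](C)C; iodine II
Why: A second Negishi carboalumination and iodinolysis sets the second E-trisubstituted alkene in the same way, the existing trisubstituted alkenes being inert to the reagent.

Step 6
Reactants: 13 (1E,5E,8S)-8-(tert-butyldimethylsilyloxy)-1-iodo-2,6,10-trimethylundeca-1,5,9-triene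
Product: 15 (3E,7E,10S)-10-(tert-butyldimethylsilyloxy)-4,8,12-trimethyltrideca-3,7,11-trien-1-ol, via alkenyllithium 14 (not isolated)
Conditions: t-BuLi (2.1 equiv), Et2O, −78 °C; then oxirane, −78 → 0 °C; aqueous work-up
Reagents that add atoms: oxirane C1CO1
Why: Iodine–lithium exchange with retention of alkene geometry and SN2 opening of oxirane by the alkenyllithium add the two-carbon link to the ring.

Step 7
Reactants: 15 (3E,7E,10S)-10-(tert-butyldimethylsilyloxy)-4,8,12-trimethyltrideca-3,7,11-trien-1-ol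
Product: 16 (3E,7E,10S)-1-bromo-10-(tert-butyldimethylsilyloxy)-4,8,12-trimethyltrideca-3,7,11-triene
Conditions: CBr4, PPh3, 2,6-lutidine, CH2Cl2, 0 °C
Reagents that add atoms: tetrabromomethane BrC(Br)(Br)Br
Why: Appel bromination of a primary homoallylic alcohol under buffered conditions that the allylic silyl ether should tolerate.

**Ring B**

Step 8
Reactants: 17 geraniol
Product: 18 (2S,3S)-2,3-epoxygeraniol
Conditions: Ti(OiPr)4 (5 mol%), L-(+)-diethyl tartrate (6 mol%), t-BuOOH, 4 Å MS, CH2Cl2, −20 °C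
Reagents that add atoms: tert-butyl hydroperoxide CC(C)(C)OO
Why: Sharpless asymmetric epoxidation, in which the titanium L-(+)-tartrate complex delivers oxygen to one face of the allylic alcohol alkene only, sets the tertiary C–O centre that becomes C4.

Step 9
Reactants: 18 (2S,3S)-2,3-epoxygeraniol
Product: 19 (2R,3S)-2-(iodomethyl)-3-methyl-3-(4-methylpent-3-en-1-yl)oxirane
Conditions: I2, PPh3, imidazole, Et2O/MeCN, 0 °C
Reagents that add atoms: iodine II
Why: Appel-type iodination of the primary alcohol leaves the epoxide intact (the descriptor at C2 changes only through the priority rules).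

Step 10
Reactants: 19 (2R,3S)-2-(iodomethyl)-3-methyl-3-(4-methylpent-3-en-1-yl)oxirane
Product: 20 (S)-linalool
Conditions: Zn dust, AcOH, EtOH, rt
Reagents that add atoms: none
Why: Zinc-mediated reductive ring opening of a 2,3-epoxy iodide (a reductive β-elimination) gives the transposed tertiary allylic alcohol without touching the C–O bond of the stereocentre.

Step 11
Reactants: 20 (S)-linalool
Product: 22 (5S)-5-methyl-5-vinyltetrahydrofuran-2-ol (lactol form of (4S)-4-hydroxy-4-methylhex-5-enal as an anomer mixture), via ozonide 21 (not isolated)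
Conditions: O3 (about 1 equiv, indicator end point), CH2Cl2, −78 °C; then Me2S, −78 °C → rt
Reagents that add atoms: ozone [O-][O+]=O
Why: Chemoselective ozonolysis of the electron-rich trisubstituted alkene in the presence of the vinyl group, with reductive work-up to the aldehyde, which closes to the lactol.

Step 12
Reactants: 22 (5S)-5-methyl-5-vinyltetrahydrofuran-2-ol
Product: 23 (6S)-6-methylocta-1,7-diene-3,6-diol (C3 epimers)
Conditions: CH2=CHMgBr (3 equiv), THF, 0 °C → rt; aqueous work-up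
Reagents that add atoms: vinylmagnesium bromide C=C[Mg]Br
Why: Grignard addition to a lactol, which reacts through its open hydroxy aldehyde form; the new carbinol centre is oxidised away in step 14.

Step 13
Reactants: 23 (6S)-6-methylocta-1,7-diene-3,6-diol
Product: 24 (1S)-1-methylcyclohex-2-ene-1,4-diol (C4 epimers)
Conditions: second-generation Grubbs catalyst (2 mol%), CH2Cl2, 40 °C
Reagents that add atoms: none
Why: Ring-closing metathesis of a 1,7-diene forms six-membered ring B with loss of ethene.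

Step 14
Reactants: 24 (1S)-1-methylcyclohex-2-ene-1,4-diol
Product: 25 (4S)-4-hydroxy-4-methylcyclohex-2-en-1-one
Conditions: MnO2, CH2Cl2, rt
Reagents that add atoms: none
Why: MnO2 oxidation of the secondary allylic alcohol; the tertiary alcohol cannot be oxidised.

Step 15
Reactants: 25 (4S)-4-hydroxy-4-methylcyclohex-2-en-1-one
Product: 26 (4S)-4-methyl-4-(trimethylsilyloxy)cyclohex-2-en-1-one
Conditions: Me3SiCl, imidazole, DMF, rt
Reagents that add atoms: chlorotrimethylsilane C[Si](C)(C)Cl
Why: Silylation of the tertiary alcohol, so that the chain organometallic of step 17 is not consumed by the hydroxyl proton.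

**Annulation reagent**

Step 16
Reactants: 27 (1-bromovinyl)trimethylsilane; 28 propanoic anhydride
Product: 30 2-(trimethylsilyl)pent-1-en-3-one, via vinyl Grignard reagent 29 (not isolated)
Conditions: 27, Mg, THF, reflux; then added to 28 (excess), THF, −78 °C
Reagents that add atoms: none
Why: Acylation of an α-silylvinyl Grignard reagent with an anhydride at low temperature stops at the ketone and gives the silyl-stabilised equivalent of ethyl vinyl ketone.

**Union, ring A and end game**

Step 17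
Reactants: 16 chain bromide; 26 (4S)-4-methyl-4-(trimethylsilyloxy)cyclohex-2-en-1-one
Product: 32 (4S)-4-methyl-3-SC-1,4-bis(trimethylsilyloxy)cyclohex-1-ene (C3 epimers), via chain Grignard reagent 31 (not isolated)
Conditions: 16, Mg, THF, rt; then CuBr·SMe2 (10 mol%), HMPA, −78 °C; 26 and Me3SiCl, −78 → −40 °C; Et3N
Reagents that add atoms: chlorotrimethylsilane C[Si](C)(C)Cl
Why: Copper-catalysed conjugate addition of a Grignard reagent accelerated by chlorosilane, which traps the C1–C6 enolate regiospecifically; the configuration at C5 is erased in step 18.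

Step 18
Reactants: 32 (4S)-4-methyl-3-SC-1,4-bis(trimethylsilyloxy)cyclohex-1-ene
Product: 34 (4S)-4-hydroxy-4-methyl-3-SC-cyclohex-2-en-1-one, via silyloxy enone 33 (not isolated)
Conditions: Pd(OAc)2 (1.1 equiv), MeCN, rt; then Bu4NF (1.1 equiv), THF, 0 °C
Reagents that add atoms: none
Why: Saegusa oxidation (palladation of the enol silyl ether and β-hydride elimination of the C5 hydrogen) restores the enone with the chain on its β-carbon, and one equivalent of fluoride at 0 °C should remove the trimethylsilyl ether while the tert-butyldimethylsilyl ether stays.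

Step 19
Reactants: 34 (4S)-4-hydroxy-4-methyl-3-SC-cyclohex-2-en-1-one
Product: 36 (3S,4S)-3,4-dimethyl-3-SC-1,4-bis(trimethylsilyloxy)cyclohex-1-ene, via magnesium enolate 35 (not isolated)
Conditions: MeMgCl (4 equiv), THF, −78 → 0 °C; then Me3SiCl, Et3N, HMPA, −78 °C → rt
Reagents that add atoms: methylmagnesium chloride C[Mg]Cl; chlorotrimethylsilane C[Si](C)(C)Cl
Why: Alkoxide-directed conjugate addition of a Grignard reagent to a γ-hydroxy enone, in which the chloromagnesium alkoxide at C4 binds a second equivalent of reagent and delivers methyl to C5 on its own face, so the new quaternary centre should carry CH3 cis to the C4 oxygen, and silylation fixes the C1–C6 enolate.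

Step 20
Reactants: 36 (3S,4S)-3,4-dimethyl-3-SC-1,4-bis(trimethylsilyloxy)cyclohex-1-ene; 30 2-(trimethylsilyl)pent-1-en-3-one
Product: 39 (2S,3S,4S)-3,4-dimethyl-2-(3-oxopentyl)-3-SC-4-(trimethylsilyloxy)cyclohexan-1-one, via lithium enolate 37 (not isolated), via silyl diketone 38 (not isolated)
Conditions: MeLi (1.05 equiv), THF, 0 °C; then 30, −78 → −30 °C; aqueous work-up; then K2CO3 (cat.), MeOH, 0 °C
Reagents that add atoms: none
Why: Methyllithium cleavage of the enol silyl ether gives the regiodefined lithium enolate for a Michael addition to the α-silyl vinyl ketone, where axial attack at C6 anti to the pseudoaxial C5 chain, in the half-chair that holds the C4 silyloxy group and not the C4 methyl axial, should place the arm cis to the C4 oxygen and the C5 methyl, and brief carbonate methanolysis then removes only the C-silyl group.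

Step 21
Reactants: 39 (2S,3S,4S)-3,4-dimethyl-2-(3-oxopentyl)-3-SC-4-(trimethylsilyloxy)cyclohexan-1-one
Product: 41 (4aR,5S,6S)-1,5,6-trimethyl-5-SC-6-(trimethylsilyloxy)-4,4a,5,6,7,8-hexahydronaphthalen-2(3H)-one, via ring A ketol 40 (not isolated)
Conditions: pyrrolidine (0.5 equiv), AcOH (0.5 equiv), toluene, 60 °C
Reagents that add atoms: none
Why: Pyrrolidinium acetate converts the unhindered ethyl ketone into its enamine, whose methyl-bearing carbon adds to the C1 ring carbonyl to give ketol 40, and loss of water through the iminium ion yields the conjugated enone; the closest known reaction type is the aldol cyclodehydration that completes a Robinson annulation with ethyl vinyl ketone. Ring A closes in the 6-(enolexo)-exo-trig mode and holds C6, the two arm methylenes, the ketone carbon, the methyl-bearing carbon and C1. No stereocentre is created, because both new ring atoms end as sp2 carbons, but the ring fixes the tetrasubstituted alkene with the carbonyl carbon cis to C6 and the methyl cis to C2. The selectivity needed is constitutional: aldol adducts of the C2 enolate with the side-chain ketone are bridged and cannot dehydrate, and attack from the inner arm methylene would close a four-membered ring, so only the desired pairing drains to the conjugated octalone. The buffered amine medium avoids alkoxide bases and the hindered C1 ketone, flanked by C6 and quaternary C5, is not expected to form an enamine itself, so the C6 configuration from step 20 should be carried through unchanged.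

Step 22
Reactants: 41 ring A octalone
Product: 43 3-hydroxy derivative of octalone 41 (C3 epimers), via sodium dienolate 42 (not isolated)
Conditions: NaN(SiMe3)2, THF, −78 °C; then 3-phenyl-2-(phenylsulfonyl)oxaziridine, −78 °C; aqueous work-up
Reagents that add atoms: 3-phenyl-2-(phenylsulfonyl)oxaziridine O=S(=O)(N1OC1c1ccccc1)c1ccccc1
Why: Kinetic deprotonation of the enone at its saturated α-carbon gives the cross-conjugated dienolate, which is hydroxylated by the N-sulfonyloxaziridine (enolate hydroxylation) without attack on the chain alkenes; the new carbinol centre is destroyed in step 23.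

Step 23
Reactants: 43 3-hydroxy derivative of octalone 41
Product: 44 methyl (2Z)-2-[(2R,3S,4S)-3,4-dimethyl-2-(2-oxoethyl)-3-SC-4-(trimethylsilyloxy)cyclohexylidene]propanoate
Conditions: Pb(OAc)4 (1.2 equiv), MeOH/toluene 1:1, 0 °C
Reagents that add atoms: methanol CO
Why: Criegee-type cleavage of an α-ketol in methanol, through the hemiketal, opens ring A between the carbonyl and the carbinol carbon and releases the Z-enoate and the two-carbon aldehyde arm at different oxidation levels.

Step 24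
Reactants: 44 aldehyde ester
Product: 45 methyl (2Z)-2-[(2R,3S,4S)-2-allyl-3,4-dimethyl-3-SC-4-(trimethylsilyloxy)cyclohexylidene]propanoate
Conditions: Ph3PCH3Br, KN(SiMe3)2, THF, 0 °C; then 44, −78 → 0 °C
Reagents that add atoms: methyltriphenylphosphonium bromide C[P+](c1ccccc1)(c1ccccc1)c1ccccc1.[Br-]
Why: Wittig methylenation adds the third arm carbon at the aldehyde, the hindered conjugated ester being inert to the ylide.

Step 25
Reactants: 45 alkene ester
Product: 47 methyl (2Z)-2-[(2R,3S,4S)-2-(3-hydroxypropyl)-3,4-dimethyl-3-SC-4-(trimethylsilyloxy)cyclohexylidene]propanoate, via alkylborane 46 (not isolated)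
Conditions: 9-BBN (2 equiv), THF, 0 °C → rt; then aqueous NaOAc, 30% H2O2, 0 °C → rt
Reagents that add atoms: hydrogen peroxide OO
Why: Anti-Markovnikov hydroboration with 9-BBN is selective for the monosubstituted alkene over the trisubstituted chain alkenes and the enoate, and buffered peroxide oxidation gives the primary alcohol.

Step 26
Reactants: 47 hydroxy ester
Product: 48 (2Z)-2-[(2R,3S,4S)-2-(3-hydroxypropyl)-3,4-dimethyl-3-SC-4-(trimethylsilyloxy)cyclohexylidene]propan-1-ol
Conditions: iBu2AlH (5 equiv), CH2Cl2, −78 → −20 °C; aqueous potassium sodium tartrate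
Reagents that add atoms: none
Why: 1,2-Reduction of the conjugated ester by the aluminium hydride gives the allylic alcohol without change of alkene geometry.

Step 27
Reactants: 48 diol
Product: 49 (2Z)-2-[(2R,3S,4S)-2-(3-hydroxypropyl)-3,4-dimethyl-3-SC-4-(trimethylsilyloxy)cyclohexylidene]propanal
Conditions: MnO2, CH2Cl2, rt
Reagents that add atoms: none
Why: MnO2 oxidises only the allylic primary alcohol and leaves the saturated primary alcohol, so the Z-enal appears with the geometry set by ring A.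

Step 28
Reactants: 49 silylated enal
Product: 50 (2Z)-2-[(2R,3S,4S)-4-hydroxy-2-(3-hydroxypropyl)-3-[(3E,7E,10S)-10-hydroxy-4,8,12-trimethyltrideca-3,7,11-trien-1-yl]-3,4-dimethylcyclohexylidene]propanal
Conditions: Bu4NF, AcOH, THF, 0 °C → rt
Reagents that add atoms: none
Why: Buffered fluoride desilylation removes both silyl ethers without enolising the enal.

Step 29
Reactants: 50 triol enal
Product: 51 CNP0161066.1, (2Z)-2-[(2R,3S,4S)-4-hydroxy-2-(3-hydroxypropyl)-3-[(3E,7E,10S)-10-hydroxy-10-[(2R)-3,3-dimethyloxiran-2-yl]-4,8-dimethyldeca-3,7-dien-1-yl]-3,4-dimethylcyclohexylidene]propanal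
Conditions: VO(acac)2 (5 mol%), t-BuOOH (1.3 equiv), CH2Cl2, 0 °C
Reagents that add atoms: tert-butyl hydroperoxide CC(C)(C)OO
Why: Vanadium-catalysed hydroxyl-directed epoxidation is selective for the allylic alcohol alkene, and allylic 1,3-strain between the carbinol substituent and the cis methyl group fixes the reactive conformer so that oxygen is delivered on the hydroxyl face to give the threo (2R) epoxide.

**Compound list**
1 | 3-methylbut-2-enal (prenal) | CC(C)=CC=O | starting material
2 | allenylboronic acid pinacol ester | C=C=CB1OC(C)(C)C(C)(C)O1 | starting material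
3 | pinacol borate ester of 4 | C#CC[C@H](OB1OC(C)(C)C(C)(C)O1)C=C(C)C | intermediate
4 | (4S)-6-methylhept-5-en-1-yn-4-ol | C#CC[C@H](O)C=C(C)C | intermediate
5 | (4S)-4-(tert-butyldimethylsilyloxy)-6-methylhept-5-en-1-yne | C#CC[C@H](O[Si](C)(C)C(C)(C)C)C=C(C)C | intermediate
6 | dimethyl[(1E,4S)-4-(tert-butyldimethylsilyloxy)-2,6-dimethylhepta-1,5-dien-1-yl]alane | C[Al](C)/C=C(\C)C[C@H](O[Si](C)(C)C(C)(C)C)C=C(C)C | intermediate
7 | (1E,4S)-4-(tert-butyldimethylsilyloxy)-1-iodo-2,6-dimethylhepta-1,5-diene | I/C=C(\C)C[C@H](O[Si](C)(C)C(C)(C)C)C=C(C)C | intermediate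
8 | (4-iodobut-1-yn-1-yl)trimethylsilane | C[Si](C)(C)C#CCCI | starting material
9 | [4-(trimethylsilyl)but-3-yn-1-yl]zinc iodide | C[Si](C)(C)C#CCC[Zn]I | intermediate
10 | (4S,6E)-4-(tert-butyldimethylsilyloxy)-2,6-dimethyl-11-(trimethylsilyl)undeca-2,6-dien-10-yne | C[Si](C)(C)C#CCC/C=C(\C)C[C@H](O[Si](C)(C)C(C)(C)C)C=C(C)C | intermediate
11 | (4S,6E)-4-(tert-butyldimethylsilyloxy)-2,6-dimethylundeca-2,6-dien-10-yne | C#CCC/C=C(\C)C[C@H](O[Si](C)(C)C(C)(C)C)C=C(C)C | intermediate
12 | dimethyl[(1E,5E,8S)-8-(tert-butyldimethylsilyloxy)-2,6,10-trimethylundeca-1,5,9-trien-1-yl]alane | C[Al](C)/C=C(\C)CC/C=C(\C)C[C@H](O[Si](C)(C)C(C)(C)C)C=C(C)C | intermediate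
13 | (1E,5E,8S)-8-(tert-butyldimethylsilyloxy)-1-iodo-2,6,10-trimethylundeca-1,5,9-triene | I/C=C(\C)CC/C=C(\C)C[C@H](O[Si](C)(C)C(C)(C)C)C=C(C)C | intermediate
14 | [(1E,5E,8S)-8-(tert-butyldimethylsilyloxy)-2,6,10-trimethylundeca-1,5,9-trien-1-yl]lithium | [Li]/C=C(\C)CC/C=C(\C)C[C@H](O[Si](C)(C)C(C)(C)C)C=C(C)C | intermediate
15 | (3E,7E,10S)-10-(tert-butyldimethylsilyloxy)-4,8,12-trimethyltrideca-3,7,11-trien-1-ol | OCC/C=C(\C)CC/C=C(\C)C[C@H](O[Si](C)(C)C(C)(C)C)C=C(C)C | intermediate
16 | (3E,7E,10S)-1-bromo-10-(tert-butyldimethylsilyloxy)-4,8,12-trimethyltrideca-3,7,11-triene | BrCC/C=C(\C)CC/C=C(\C)C[C@H](O[Si](C)(C)C(C)(C)C)C=C(C)C | intermediate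
17 | geraniol, (2E)-3,7-dimethylocta-2,6-dien-1-ol | CC(C)=CCC/C(C)=C/CO | starting material
18 | (2S,3S)-2,3-epoxygeraniol, [(2S,3S)-3-methyl-3-(4-methylpent-3-en-1-yl)oxiran-2-yl]methanol | CC(C)=CCC[C@]1(C)O[C@H]1CO | intermediate
19 | (2R,3S)-2-(iodomethyl)-3-methyl-3-(4-methylpent-3-en-1-yl)oxirane | CC(C)=CCC[C@]1(C)O[C@H]1CI | intermediate
20 | (S)-linalool, (3S)-3,7-dimethylocta-1,6-dien-3-ol | CC(C)=CCC[C@](C)(O)C=C | intermediate
21 | 5-[(3S)-3-hydroxy-3-methylpent-4-en-1-yl]-3,3-dimethyl-1,2,4-trioxolane (ozonide) | CC1(C)OOC(CC[C@](C)(O)C=C)O1 | intermediate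
22 | (5S)-5-methyl-5-vinyltetrahydrofuran-2-ol (anomers; lactol of (4S)-4-hydroxy-4-methylhex-5-enal) | OC1CC[C@@](C)(C=C)O1 | intermediate
23 | (6S)-6-methylocta-1,7-diene-3,6-diol (C3 epimers) | C=CC(O)CC[C@](C)(O)C=C | intermediate
24 | (1S)-1-methylcyclohex-2-ene-1,4-diol (C4 epimers) | OC1CC[C@](C)(O)C=C1 | intermediate
25 | (4S)-4-hydroxy-4-methylcyclohex-2-en-1-one | O=C1CC[C@](C)(O)C=C1 | intermediate
26 | (4S)-4-methyl-4-(trimethylsilyloxy)cyclohex-2-en-1-one | O=C1CC[C@](C)(O[Si](C)(C)C)C=C1 | intermediate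
27 | (1-bromovinyl)trimethylsilane | C=C(Br)[Si](C)(C)C | starting material
28 | propanoic anhydride | CCC(=O)OC(=O)CC | starting material
29 | [1-(trimethylsilyl)vinyl]magnesium bromide | C=C([Mg]Br)[Si](C)(C)C | intermediate
30 | 2-(trimethylsilyl)pent-1-en-3-one | C=C([Si](C)(C)C)C(=O)CC | intermediate
31 | [(3E,7E,10S)-10-(tert-butyldimethylsilyloxy)-4,8,12-trimethyltrideca-3,7,11-trien-1-yl]magnesium bromide | Br[Mg]CC/C=C(\C)CC/C=C(\C)C[C@H](O[Si](C)(C)C(C)(C)C)C=C(C)C | intermediate
32 | (4S)-4-methyl-3-SC-1,4-bis(trimethylsilyloxy)cyclohex-1-ene (C3 epimers) | C[Si](C)(C)OC1=CC(CC/C=C(\C)CC/C=C(\C)C[C@H](O[Si](C)(C)C(C)(C)C)C=C(C)C)[C@@](C)(O[Si](C)(C)C)CC1 | intermediate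
33 | (4S)-4-methyl-3-SC-4-(trimethylsilyloxy)cyclohex-2-en-1-one | O=C1CC[C@](C)(O[Si](C)(C)C)C(CC/C=C(\C)CC/C=C(\C)C[C@H](O[Si](C)(C)C(C)(C)C)C=C(C)C)=C1 | intermediate
34 | (4S)-4-hydroxy-4-methyl-3-SC-cyclohex-2-en-1-one | O=C1CC[C@](C)(O)C(CC/C=C(\C)CC/C=C(\C)C[C@H](O[Si](C)(C)C(C)(C)C)C=C(C)C)=C1 | intermediate
35 | bis(chloromagnesium) salt of (3S,4S)-3,4-dimethyl-3-SC-cyclohex-1-ene-1,4-diol (enolate and alkoxide) | Cl[Mg]OC1=C[C@](C)(CC/C=C(\C)CC/C=C(\C)C[C@H](O[Si](C)(C)C(C)(C)C)C=C(C)C)[C@@](C)(O[Mg]Cl)CC1 | intermediate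
36 | (3S,4S)-3,4-dimethyl-3-SC-1,4-bis(trimethylsilyloxy)cyclohex-1-ene | C[Si](C)(C)OC1=C[C@](C)(CC/C=C(\C)CC/C=C(\C)C[C@H](O[Si](C)(C)C(C)(C)C)C=C(C)C)[C@@](C)(O[Si](C)(C)C)CC1 | intermediate
37 | lithium (3S,4S)-3,4-dimethyl-3-SC-4-(trimethylsilyloxy)cyclohex-1-en-1-olate | [Li]OC1=C[C@](C)(CC/C=C(\C)CC/C=C(\C)C[C@H](O[Si](C)(C)C(C)(C)C)C=C(C)C)[C@@](C)(O[Si](C)(C)C)CC1 | intermediate
38 | (2S,3S,4S)-3,4-dimethyl-2-[3-oxo-2-(trimethylsilyl)pentyl]-3-SC-4-(trimethylsilyloxy)cyclohexan-1-one (epimers at the silyl carbon) | O=C1CC[C@](C)(O[Si](C)(C)C)[C@@](C)(CC/C=C(\C)CC/C=C(\C)C[C@H](O[Si](C)(C)C(C)(C)C)C=C(C)C)[C@@H]1CC([Si](C)(C)C)C(=O)CC | intermediate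
39 | (2S,3S,4S)-3,4-dimethyl-2-(3-oxopentyl)-3-SC-4-(trimethylsilyloxy)cyclohexan-1-one | O=C1CC[C@](C)(O[Si](C)(C)C)[C@@](C)(CC/C=C(\C)CC/C=C(\C)C[C@H](O[Si](C)(C)C(C)(C)C)C=C(C)C)[C@@H]1CCC(=O)CC | intermediate
40 | (4aS,5S,6S)-8a-hydroxy-1,5,6-trimethyl-5-SC-6-(trimethylsilyloxy)octahydronaphthalen-2(1H)-one (ring A ketol; C1 and C8a epimers) | CC1C2(O)CC[C@](C)(O[Si](C)(C)C)[C@@](C)(CC/C=C(\C)CC/C=C(\C)C[C@H](O[Si](C)(C)C(C)(C)C)C=C(C)C)[C@@H]2CCC1=O | intermediate
41 | (4aR,5S,6S)-1,5,6-trimethyl-5-SC-6-(trimethylsilyloxy)-4,4a,5,6,7,8-hexahydronaphthalen-2(3H)-one (ring A octalone) | CC1=C2CC[C@](C)(O[Si](C)(C)C)[C@@](C)(CC/C=C(\C)CC/C=C(\C)C[C@H](O[Si](C)(C)C(C)(C)C)C=C(C)C)[C@@H]2CCC1=O | intermediate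
42 | sodium dienolate of 41 (enolate towards C3 of ring A) | CC1=C2CC[C@](C)(O[Si](C)(C)C)[C@@](C)(CC/C=C(\C)CC/C=C(\C)C[C@H](O[Si](C)(C)C(C)(C)C)C=C(C)C)[C@@H]2CC=C1O[Na] | intermediate
43 | (4aR,5S,6S)-3-hydroxy-1,5,6-trimethyl-5-SC-6-(trimethylsilyloxy)-4,4a,5,6,7,8-hexahydronaphthalen-2(3H)-one (C3 epimers) | CC1=C2CC[C@](C)(O[Si](C)(C)C)[C@@](C)(CC/C=C(\C)CC/C=C(\C)C[C@H](O[Si](C)(C)C(C)(C)C)C=C(C)C)[C@@H]2CC(O)C1=O | intermediate
44 | methyl (2Z)-2-[(2R,3S,4S)-3,4-dimethyl-2-(2-oxoethyl)-3-SC-4-(trimethylsilyloxy)cyclohexylidene]propanoate | C/C(C(=O)OC)=C1\CC[C@](C)(O[Si](C)(C)C)[C@@](C)(CC/C=C(\C)CC/C=C(\C)C[C@H](O[Si](C)(C)C(C)(C)C)C=C(C)C)[C@@H]1CC=O | intermediate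
45 | methyl (2Z)-2-[(2R,3S,4S)-2-allyl-3,4-dimethyl-3-SC-4-(trimethylsilyloxy)cyclohexylidene]propanoate | C/C(C(=O)OC)=C1\CC[C@](C)(O[Si](C)(C)C)[C@@](C)(CC/C=C(\C)CC/C=C(\C)C[C@H](O[Si](C)(C)C(C)(C)C)C=C(C)C)[C@@H]1CC=C | intermediate
46 | B-alkyl-9-borabicyclo[3.3.1]nonane from 45 (boron on the terminal arm carbon) | C/C(C(=O)OC)=C1\CC[C@](C)(O[Si](C)(C)C)[C@@](C)(CC/C=C(\C)CC/C=C(\C)C[C@H](O[Si](C)(C)C(C)(C)C)C=C(C)C)[C@@H]1CCCB2C3CCCC2CCC3 | intermediate
47 | methyl (2Z)-2-[(2R,3S,4S)-2-(3-hydroxypropyl)-3,4-dimethyl-3-SC-4-(trimethylsilyloxy)cyclohexylidene]propanoate | C/C(C(=O)OC)=C1\CC[C@](C)(O[Si](C)(C)C)[C@@](C)(CC/C=C(\C)CC/C=C(\C)C[C@H](O[Si](C)(C)C(C)(C)C)C=C(C)C)[C@@H]1CCCO | intermediate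
48 | (2Z)-2-[(2R,3S,4S)-2-(3-hydroxypropyl)-3,4-dimethyl-3-SC-4-(trimethylsilyloxy)cyclohexylidene]propan-1-ol | C/C(CO)=C1\CC[C@](C)(O[Si](C)(C)C)[C@@](C)(CC/C=C(\C)CC/C=C(\C)C[C@H](O[Si](C)(C)C(C)(C)C)C=C(C)C)[C@@H]1CCCO | intermediate
49 | (2Z)-2-[(2R,3S,4S)-2-(3-hydroxypropyl)-3,4-dimethyl-3-SC-4-(trimethylsilyloxy)cyclohexylidene]propanal | C/C(C=O)=C1\CC[C@](C)(O[Si](C)(C)C)[C@@](C)(CC/C=C(\C)CC/C=C(\C)C[C@H](O[Si](C)(C)C(C)(C)C)C=C(C)C)[C@@H]1CCCO | intermediate
50 | (2Z)-2-[(2R,3S,4S)-4-hydroxy-2-(3-hydroxypropyl)-3-[(3E,7E,10S)-10-hydroxy-4,8,12-trimethyltrideca-3,7,11-trien-1-yl]-3,4-dimethylcyclohexylidene]propanal | C/C(C=O)=C1\CC[C@](C)(O)[C@@](C)(CC/C=C(\C)CC/C=C(\C)C[C@H](O)C=C(C)C)[C@@H]1CCCO | intermediate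
51 | CNP0161066.1, (2Z)-2-[(2R,3S,4S)-4-hydroxy-2-(3-hydroxypropyl)-3-[(3E,7E,10S)-10-hydroxy-10-[(2R)-3,3-dimethyloxiran-2-yl]-4,8-dimethyldeca-3,7-dien-1-yl]-3,4-dimethylcyclohexylidene]propanal | C/C(C=O)=C1\CC[C@](C)(O)[C@@](C)(CC/C=C(\C)CC/C=C(\C)C[C@H](O)[C@H]2OC2(C)C)[C@@H]1CCCO | target

**Count**
Total steps: 29. Longest linear sequence: 21 steps (geraniol, steps 8–15, then steps 17–29); the chain branch is 20 steps (steps 1–7, then 17–29).

**Steps most likely to fail**

Step 19. The Grignard reagent may add 1,2 to the ketone, or internal delivery may not overcome the crowding of a quaternary centre next to the tertiary carbinol. The fallback reverses the order in which the two C5 substituents arrive and sets out from silyloxy enone 26. Conjugate addition of Me2CuLi with Me3SiCl gives the methyl-substituted enol silyl ether F1. Saegusa oxidation with Pd(OAc)2 gives the β-methyl enone F2. Copper-catalysed addition of chain Grignard reagent 31 (CuBr·SMe2, Me3SiCl, HMPA) to F2 should occur by axial attack anti to the pseudoaxial C4 silyloxy group, which places the chain trans to oxygen. The chlorosilane traps the enolate, so the sequence comes back to the route at bis-silyl enol ether 36.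

Step 20. The Michael acceptor may approach C6 with poor or reversed facial selectivity, or proton transfer may outrun carbon–carbon bond formation at the hindered enolate. The fallback lets a proton, not carbon, enter C6 last, and sets out from bis-silyl enol ether 36 through its lithium enolate 37. Dimethylmethyleneiminium iodide gives the Mannich base F3. Quaternisation with MeI and elimination with NaHCO3 give the α-methylene ketone F4. The regiochemically pure lithium enolate of butan-2-one (from 2-(trimethylsilyloxy)but-1-ene and MeLi) adds in conjugate fashion to F4 and gives the ring lithium enolate F5. Protonation of F5 at −78 °C with 2,6-di-tert-butylphenol puts hydrogen on the face that an electrophile prefers and so turns the arm to the other face. The sequence comes back to the route at diketone 39.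

Step 23. Hemiketal formation at the hindered conjugated ketone may be too slow, so that the ketol is not cleaved before Pb(OAc)4 attacks other sites. The fallback cleaves a diol and sets out from hydroxy enone 43. Luche reduction (NaBH4, CeCl3·7H2O, MeOH) gives the ring A diol F6. NaIO4 in THF/H2O gives the Z-enal aldehyde F7. One equivalent of Ph3P=CH2 at −78 °C should methylenate only the saturated aldehyde and give the enal alkene F8. A second Luche reduction gives the allylic alcohol F9. 9-BBN gives the alkylborane F10, and buffered H2O2 oxidation comes back to the route at diol 48.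

**Further compounds**
F1 | step 19 | (4S)-3,4-dimethyl-1,4-bis(trimethylsilyloxy)cyclohex-1-ene (C3 epimers) | C[Si](C)(C)OC1=CC(C)[C@@](C)(O[Si](C)(C)C)CC1
F2 | step 19 | (4S)-3,4-dimethyl-4-(trimethylsilyloxy)cyclohex-2-en-1-one | O=C1CC[C@](C)(O[Si](C)(C)C)C(C)=C1
F3 | step 20 | (3S,4S)-2-[(dimethylamino)methyl]-3,4-dimethyl-3-SC-4-(trimethylsilyloxy)cyclohexan-1-one (C2 epimers) | O=C1CC[C@](C)(O[Si](C)(C)C)[C@@](C)(CC/C=C(\C)CC/C=C(\C)C[C@H](O[Si](C)(C)C(C)(C)C)C=C(C)C)C1CN(C)C
F4 | step 20 | (3S,4S)-3,4-dimethyl-2-methylidene-3-SC-4-(trimethylsilyloxy)cyclohexan-1-one | O=C1CC[C@](C)(O[Si](C)(C)C)[C@@](C)(CC/C=C(\C)CC/C=C(\C)C[C@H](O[Si](C)(C)C(C)(C)C)C=C(C)C)C1=C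
F5 | step 20 | lithium (3S,4S)-3,4-dimethyl-2-(3-oxopentyl)-3-SC-4-(trimethylsilyloxy)cyclohex-1-en-1-olate | [Li]OC1=C(CCC(=O)CC)[C@](C)(CC/C=C(\C)CC/C=C(\C)C[C@H](O[Si](C)(C)C(C)(C)C)C=C(C)C)[C@@](C)(O[Si](C)(C)C)CC1
F6 | step 23 | (4aR,5S,6S)-1,5,6-trimethyl-5-SC-6-(trimethylsilyloxy)-2,3,4,4a,5,6,7,8-octahydronaphthalene-2,3-diol (epimers at C2 and C3) | CC1=C2CC[C@](C)(O[Si](C)(C)C)[C@@](C)(CC/C=C(\C)CC/C=C(\C)C[C@H](O[Si](C)(C)C(C)(C)C)C=C(C)C)[C@@H]2CC(O)C1O
F7 | step 23 | (2Z)-2-[(2R,3S,4S)-3,4-dimethyl-2-(2-oxoethyl)-3-SC-4-(trimethylsilyloxy)cyclohexylidene]propanal | C/C(C=O)=C1\CC[C@](C)(O[Si](C)(C)C)[C@@](C)(CC/C=C(\C)CC/C=C(\C)C[C@H](O[Si](C)(C)C(C)(C)C)C=C(C)C)[C@@H]1CC=O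
F8 | step 23 | (2Z)-2-[(2R,3S,4S)-2-allyl-3,4-dimethyl-3-SC-4-(trimethylsilyloxy)cyclohexylidene]propanal | C/C(C=O)=C1\CC[C@](C)(O[Si](C)(C)C)[C@@](C)(CC/C=C(\C)CC/C=C(\C)C[C@H](O[Si](C)(C)C(C)(C)C)C=C(C)C)[C@@H]1CC=C
F9 | step 23 | (2Z)-2-[(2R,3S,4S)-2-allyl-3,4-dimethyl-3-SC-4-(trimethylsilyloxy)cyclohexylidene]propan-1-ol | C/C(CO)=C1\CC[C@](C)(O[Si](C)(C)C)[C@@](C)(CC/C=C(\C)CC/C=C(\C)C[C@H](O[Si](C)(C)C(C)(C)C)C=C(C)C)[C@@H]1CC=C
F10 | step 23 | B-alkyl-9-borabicyclo[3.3.1]nonane from F9 (boron on the terminal arm carbon) | C/C(CO)=C1\CC[C@](C)(O[Si](C)(C)C)[C@@](C)(CC/C=C(\C)CC/C=C(\C)C[C@H](O[Si](C)(C)C(C)(C)C)C=C(C)C)[C@@H]1CCCB2C3CCCC2CCC3
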